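Numbering and configuration: ring A is the cyclopentane C1–C5 (C1 quaternary, bonded to CH3, C2, C10 and C5; C4 is the isopropyl carbinol). Ring B is C1, C5, C6 (O-vanilloyl), C7, C8 (CH3), C9, C10. The SMILES reads as (1R,4R,5S,6R,8R,9S): trans fusion with C1-CH3, 4-OH and 6-O on one face (β) and H5, isopropyl and the epoxide oxygen on the other (α).
Cuts, in retrosynthetic order: phenol O–Si, the epoxide oxygen at C8/C9, the acyl–O6 bond, C5–H (from a 5,6-epoxide that already carries O6), C4–isopropyl, C5=C6 (from a C6 carbinol), C8=C9 (metathesis), C6–C7 (methallyl addition) and last C1–C5.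
Enabling feature: C1 is the methyl-bearing methine of citronellal with C5 standing where its hydrogen stood. C5 lies between C4 (ketone level) and C6 (carboxyl level), so it can be the carbenoid carbon of a diazo β-keto ester that reaches the tertiary C1–H bond across C4, C3 and C2.
Forward: (S)-citronellal supplies C9, C10, C1, its methyl and C2–C4, and ethyl diazoacetate supplies C5 and C6. Ring A closes first by C–H insertion. Ring B closes second by ring-closing metathesis after methallyl addition (C7, C8, C8-CH3). Isopropyl, O6, the vanillate and the epoxide follow.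
Stereochemistry: C1 comes from citronellal with retention. The labile C5 centre (and C6) is erased on purpose in a bicyclic dienone and rebuilt under the angular methyl: isopropyl adds α (C4), the new 4β-OH directs a β-epoxide (C6–O), a hydrogen atom enters α at C5, and the peracid attacks C8=C9 from α.

Key step: step 5

Remark: from the ketalisation to the elimination (steps 6–11) the material is carried as a mixture of C5 epimers, and from step 8 on also of C6 epimers, because step 11 removes both centres. The SMILES of these compounds leave the two centres open. The key-step product is drawn as the epimer with the ester cis to the methyl group.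

Step 1
Reactants: 1 (S)-citronellal; 2 methyltriphenylphosphonium bromide
Product: 4 (4S)-4,8-dimethylnona-1,7-diene, via methylenetriphenylphosphorane 3 (not isolated)
Conditions: 2, KOt-Bu, THF, 0 °C; then 1, 0 °C to rt
Reagents that add atoms: none
Why: Wittig methylenation of an unhindered aldehyde turns the formyl carbon into C9 of a vinyl group, and the stereocentre (the later C1) sits β to the carbonyl and is not at risk.

Step 2
Reactants: 4 (4S)-4,8-dimethylnona-1,7-diene
Product: 6 (4S)-4-methylhept-6-enal, via side-chain epoxide 5 (not isolated)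
Conditions: mCPBA (1.0 equiv), CH2Cl2, 0 °C; then H5IO6, THF/H2O, 0 °C
Reagents that add atoms: 3-chloroperbenzoic acid (mCPBA), OOC(=O)c1cccc(Cl)c1
Why: Prilezhaev epoxidation selects the electron-rich trisubstituted alkene over the monosubstituted one, and periodic acid then hydrolyses the epoxide and cleaves the glycol (Malaprade cleavage) to the aldehyde carbon that becomes C4.

Step 3
Reactants: 6 (4S)-4-methylhept-6-enal; 7 ethyl diazoacetate
Product: 8 ethyl (6S)-6-methyl-3-oxonon-8-enoate
Conditions: SnCl2 (10 mol %), CH2Cl2, rt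
Reagents that add atoms: none
Why: Roskamp homologation, in which the diazo carbon adds to the SnCl2-activated aldehyde and a 1,2-hydride shift with loss of N2 gives the β-keto ester, brings in C5 and C6 without touching the alkene.

Step 4
Reactants: 8 ethyl (6S)-6-methyl-3-oxonon-8-enoate
Product: 9 ethyl (6S)-2-diazo-6-methyl-3-oxonon-8-enoate
Conditions: p-ABSA, Et3N, MeCN, 0 °C to rt
Reagents that add atoms: 4-acetamidobenzenesulfonyl azide (p-ABSA), CC(=O)Nc1ccc(cc1)S(=O)(=O)N=[N+]=[N-]
Why: Regitz diazo transfer to the doubly activated methylene of a β-keto ester is general and mild.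

Step 5
Reactants: 9 ethyl (6S)-2-diazo-6-methyl-3-oxonon-8-enoate
Product: 11 ethyl (1R,2R)-2-allyl-2-methyl-5-oxocyclopentane-1-carboxylate, via rhodium carbenoid 10 (not isolated)
Conditions: Rh2(OAc)4 (1 mol %), CH2Cl2, 40 °C, slow addition of 9
Reagents that add atoms: none
Why: Rh2(OAc)4 takes N2 out of 9 and leaves the electrophilic carbenoid 10 at C5, flanked by the C4 ketone and the C6 ester, which inserts into the C1–H bond in one concerted, three-centre event. The closest known reaction type is the dirhodium-catalysed 1,5 C–H insertion of α-diazo β-keto esters into tertiary C–H bonds, which is established to go with retention. Ring A closes by C1–C5 bond formation through a five-membered cyclic transition state made of C5, C4, C3, C2 and C1. C1 turns quaternary with its citronellal configuration intact because C5 arrives on the face that hydrogen leaves, whereas C5 is an acidic methine that settles by enolisation (ester expected mainly trans to the longer allyl arm) and is not relied on, since step 11 erases it. The step needs site selectivity for C1–H over the methylene, methyl and allylic C–H bonds and chemoselectivity over cyclopropanation; the tertiary C–H is the most electron-rich bond and the only one within a five-membered transition state, while the vinyl group could be reached only through a seven-membered one. Slow addition to dilute catalyst should hold back carbene dimers and intermolecular cyclopropanation.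

Step 6
Reactants: 11 ethyl (1R,2R)-2-allyl-2-methyl-5-oxocyclopentane-1-carboxylate
Product: 12 ethyl (7R)-7-allyl-7-methyl-1,4-dioxaspiro[4.4]nonane-6-carboxylate (C5 epimers)
Conditions: HOCH2CH2OH, p-TsOH·H2O (cat.), toluene, reflux, Dean–Stark
Reagents that add atoms: ethylene glycol, OCCO
Why: Acid-catalysed ketalisation with azeotropic removal of water masks the C4 ketone so that C6 can be reduced alone, and the C5 epimer ratio that results is of no consequence.

Step 7
Reactants: 12 ethyl (7R)-7-allyl-7-methyl-1,4-dioxaspiro[4.4]nonane-6-carboxylate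
Product: 13 (7R)-7-allyl-7-methyl-1,4-dioxaspiro[4.4]nonane-6-carbaldehyde (C5 epimers)
Conditions: i-Bu2AlH (DIBAL-H, 1.1 equiv), CH2Cl2, −78 °C; MeOH, aq. potassium sodium tartrate
Reagents that add atoms: none
Why: Partial ester reduction with i-Bu2AlH should stop at the aldehyde because the crowded tetrahedral aluminium hemiacetal, held by a ketal oxygen, survives at −78 °C until the quench.

Step 8
Reactants: 13 (7R)-7-allyl-7-methyl-1,4-dioxaspiro[4.4]nonane-6-carbaldehyde; 14 2-methylallylmagnesium chloride
Product: 15 1-[(7R)-7-allyl-7-methyl-1,4-dioxaspiro[4.4]nonan-6-yl]-3-methylbut-3-en-1-ol (C5 and C6 epimers)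
Conditions: THF, −78 °C; aq. NH4Cl
Reagents that add atoms: none
Why: Grignard addition of an allylic magnesium reagent through a six-membered transition state forms C6–C7 even at this crowded aldehyde, and the C6 configuration is left open on purpose because step 11 removes it.

Step 9
Reactants: 15 1-[(7R)-7-allyl-7-methyl-1,4-dioxaspiro[4.4]nonan-6-yl]-3-methylbut-3-en-1-ol
Product: 16 ethylene ketal of (8aR)-4-hydroxy-6,8a-dimethyl-2,3a,4,5,8,8a-hexahydroazulen-3(1H)-one (C5 and C6 epimers)
Conditions: second-generation Grubbs catalyst RuCl2(=CHPh)(PCy3)(SIMes) (5 mol %), CH2Cl2 (2 mM), reflux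
Reagents that add atoms: none
Why: Ring-closing metathesis between the monosubstituted and the 1,1-disubstituted alkene closes ring B as a trisubstituted cycloheptene whose Z geometry is enforced by the ring, is driven by loss of ethylene and tolerates the free hydroxyl group.

Step 10
Reactants: 16 ethylene ketal of (8aR)-4-hydroxy-6,8a-dimethyl-2,3a,4,5,8,8a-hexahydroazulen-3(1H)-one
Product: 17 (8aR)-4-hydroxy-6,8a-dimethyl-2,3a,4,5,8,8a-hexahydroazulen-3(1H)-one (C5 and C6 epimers)
Conditions: 1 M HCl, THF, rt
Reagents that add atoms: water, O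
Why: Aqueous acid hydrolysis of the dioxolane frees the C4 ketone, and any dehydration that sets in already here only anticipates step 11.

Step 11
Reactants: 17 (8aR)-4-hydroxy-6,8a-dimethyl-2,3a,4,5,8,8a-hexahydroazulen-3(1H)-one
Product: 19 (8aR)-6,8a-dimethyl-2,5,8,8a-tetrahydroazulen-3(1H)-one, via C6 mesylate 18 (not isolated)
Conditions: MsCl, Et3N (excess), CH2Cl2, 0 °C to rt
Reagents that add atoms: none
Why: Mesylation and E1cB elimination through the C4 enolate funnel all C5/C6 diastereomers into one C5=C6 enone (stereoconvergence), while a weak amine base at or below room temperature should leave the doubly allylic C7 methylene alone.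

Step 12
Reactants: 19 (8aR)-6,8a-dimethyl-2,5,8,8a-tetrahydroazulen-3(1H)-one; 20 isopropyllithium
Product: 22 (3R,8aR)-3-isopropyl-6,8a-dimethyl-1,2,3,5,8,8a-hexahydroazulen-3-ol, via isopropylcerium dichloride 21 (not isolated)
Conditions: 20, anhydrous CeCl3, THF, −78 °C; then 19, −78 °C
Reagents that add atoms: none
Why: Organocerium 1,2-addition, chosen for its low basicity towards an enolisable enone, should come from the α face because C5 is planar, C10 is tied back in ring B and the pseudoaxial C1 methyl covers the β face, which sets C4 as R with the hydroxyl group β.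

Step 13
Reactants: 22 (3R,8aR)-3-isopropyl-6,8a-dimethyl-1,2,3,5,8,8a-hexahydroazulen-3-ol
Product: 23 (1R,4R,5S,6R)-5β,6β-epoxydauc-8-en-4β-ol
Conditions: VO(acac)2 (5 mol %), t-BuOOH (decane), CH2Cl2, 0 °C
Reagents that add atoms: tert-butyl hydroperoxide, CC(C)(C)OO
Why: Hydroxyl-directed vanadium-catalysed epoxidation of an allylic alcohol delivers oxygen to C5=C6 on the face of the 4β-hydroxyl group, which sets the C6–O bond (6R), and leaves the isolated C8=C9 alkene untouched.

Step 14
Reactants: 23 (1R,4R,5S,6R)-5β,6β-epoxydauc-8-en-4β-ol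
Product: 25 (3R,3aS,4R,8aR)-3-isopropyl-6,8a-dimethyl-1,2,3,3a,4,5,8,8a-octahydroazulene-3,4-diol, via titanoxy C5 radical 24 (not isolated)
Conditions: Cp2TiCl2, Zn dust, THF, rt (gives Cp2TiCl, trivalent titanium); then 23, 1,4-cyclohexadiene, rt; aq. NaH2PO4
Reagents that add atoms: none
Why: Nugent–RajanBabu reductive epoxide opening, known to turn 2,3-epoxy alcohols into 1,3-diols, breaks the C5–O bond to the tertiary radical 24 while C6–O keeps its configuration, and 1,4-cyclohexadiene should deliver hydrogen to the α face, away from the C1 methyl and the two titanium-bound oxygens at C4 and C6, which sets 5S and the trans ring fusion.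

Step 15
Reactants: 26 vanillic acid
Product: 28 4-(tert-butyldimethylsilyloxy)-3-methoxybenzoic acid, via bis-silyl derivative 27 (not isolated)
Conditions: TBSCl, imidazole, DMF, rt; then AcOH/THF/H2O, rt
Reagents that add atoms: tert-butyldimethylsilyl chloride, CC(C)(C)[Si](C)(C)Cl
Why: Exhaustive silylation followed by selective hydrolysis of the far more labile silyl ester leaves the phenol masked and the acid free.

Step 16
Reactants: 25 (3R,3aS,4R,8aR)-3-isopropyl-6,8a-dimethyl-1,2,3,3a,4,5,8,8a-octahydroazulene-3,4-diol; 28 4-(tert-butyldimethylsilyloxy)-3-methoxybenzoic acid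
Product: 29 (1R,4R,5S,6R)-4-hydroxydauc-8-en-6-yl 4-(tert-butyldimethylsilyloxy)-3-methoxybenzoate
Conditions: DCC, DMAP, CH2Cl2, rt to 40 °C
Reagents that add atoms: none
Why: Steglich esterification acylates only the secondary C6 hydroxyl group because the tertiary C4 hydroxyl group is inert to the acylpyridinium species, and no stereocentre is touched.

Step 17
Reactants: 29 (1R,4R,5S,6R)-4-hydroxydauc-8-en-6-yl 4-(tert-butyldimethylsilyloxy)-3-methoxybenzoate
Product: 30 (1R,4R,5S,6R,8R,9S)-8,9-epoxy-4-hydroxydaucan-6-yl 4-(tert-butyldimethylsilyloxy)-3-methoxybenzoate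
Conditions: mCPBA, CH2Cl2, 0 °C
Reagents that add atoms: 3-chloroperbenzoic acid (mCPBA), OOC(=O)c1cccc(Cl)c1
Why: Prilezhaev epoxidation of the only remaining alkene should take place on the α face because the C1 methyl and the C6 aroyloxy group both stand on the β face and flank C9 and C8, which sets 8R and 9S.

Step 18
Reactants: 30 (1R,4R,5S,6R,8R,9S)-8,9-epoxy-4-hydroxydaucan-6-yl 4-(tert-butyldimethylsilyloxy)-3-methoxybenzoate
Product: 31 (1R,4R,5S,6R,8R,9S)-8,9-epoxy-4-hydroxydaucan-6-yl 4-hydroxy-3-methoxybenzoate (CNP0254293.2)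
Conditions: TBAF, AcOH, THF, 0 °C
Reagents that add atoms: none
Why: Fluoride cleavage of the aryl silyl ether, buffered with acetic acid, frees the phenol without exposing ester or epoxide to base.

Compound list
1 | (S)-citronellal, (3S)-3,7-dimethyloct-6-enal | C[C@@H](CCC=C(C)C)CC=O | starting material
2 | methyltriphenylphosphonium bromide | C[P+](c1ccccc1)(c1ccccc1)c1ccccc1.[Br-] | starting material
3 | methylenetriphenylphosphorane | C=P(c1ccccc1)(c1ccccc1)c1ccccc1 | intermediate
4 | (4S)-4,8-dimethylnona-1,7-diene | C[C@@H](CCC=C(C)C)CC=C | intermediate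
5 | 2,2-dimethyl-3-[(3S)-3-methylhex-5-enyl]oxirane (side-chain epoxide, oxirane carbon unassigned) | C[C@@H](CCC1OC1(C)C)CC=C | intermediate
6 | (4S)-4-methylhept-6-enal | C[C@@H](CCC=O)CC=C | intermediate
7 | ethyl diazoacetate | CCOC(=O)C=[N+]=[N-] | starting material
8 | ethyl (6S)-6-methyl-3-oxonon-8-enoate | CCOC(=O)CC(=O)CC[C@H](C)CC=C | intermediate
9 | ethyl (6S)-2-diazo-6-methyl-3-oxonon-8-enoate (key-step precursor) | CCOC(=O)C(=[N+]=[N-])C(=O)CC[C@H](C)CC=C | intermediate
10 | rhodium carbenoid at C5 (second rhodium and acetate ligands omitted in the SMILES) | CCOC(=O)C(=[Rh])C(=O)CC[C@H](C)CC=C | intermediate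
11 | ethyl (1R,2R)-2-allyl-2-methyl-5-oxocyclopentane-1-carboxylate (ring A, key-step product, C5 epimerisable) | CCOC(=O)[C@H]1C(=O)CC[C@]1(C)CC=C | intermediate
12 | ethyl (7R)-7-allyl-7-methyl-1,4-dioxaspiro[4.4]nonane-6-carboxylate (C5 epimers) | CCOC(=O)C1[C@@](C)(CC=C)CCC12OCCO2 | intermediate
13 | (7R)-7-allyl-7-methyl-1,4-dioxaspiro[4.4]nonane-6-carbaldehyde (C5 epimers) | O=CC1[C@@](C)(CC=C)CCC12OCCO2 | intermediate
14 | 2-methylallylmagnesium chloride | CC(=C)C[Mg]Cl | starting material
15 | 1-[(7R)-7-allyl-7-methyl-1,4-dioxaspiro[4.4]nonan-6-yl]-3-methylbut-3-en-1-ol (C5 and C6 epimers) | CC(=C)CC(O)C1[C@@](C)(CC=C)CCC12OCCO2 | intermediate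
16 | ethylene ketal of (8aR)-4-hydroxy-6,8a-dimethyl-2,3a,4,5,8,8a-hexahydroazulen-3(1H)-one (rings A and B, C5 and C6 epimers) | CC1=CC[C@@]2(C)CCC3(OCCO3)C2C(O)C1 | intermediate
17 | (8aR)-4-hydroxy-6,8a-dimethyl-2,3a,4,5,8,8a-hexahydroazulen-3(1H)-one (C5 and C6 epimers) | CC1=CC[C@@]2(C)CCC(=O)C2C(O)C1 | intermediate
18 | C6 methanesulfonate of 17 | CC1=CC[C@@]2(C)CCC(=O)C2C(OS(C)(=O)=O)C1 | intermediate
19 | (8aR)-6,8a-dimethyl-2,5,8,8a-tetrahydroazulen-3(1H)-one (C4 ketone, C5=C6, C8=C9) | CC1=CC[C@@]2(C)CCC(=O)C2=CC1 | intermediate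
20 | isopropyllithium | CC(C)[Li] | starting material
21 | isopropylcerium dichloride | CC(C)[Ce](Cl)Cl | intermediate
22 | (3R,8aR)-3-isopropyl-6,8a-dimethyl-1,2,3,5,8,8a-hexahydroazulen-3-ol (4β-OH, isopropyl α) | CC1=CC[C@@]2(C)CC[C@@](O)(C(C)C)C2=CC1 | intermediate
23 | (1R,4R,5S,6R)-5β,6β-epoxydauc-8-en-4β-ol | CC1=CC[C@@]2(C)CC[C@@](O)(C(C)C)[C@]23O[C@@H]3C1 | intermediate
24 | tertiary C5 radical with C6–O–TiCp2Cl | CC1=CC[C@@]2(C)CC[C@@](O)(C(C)C)[C]2[C@H](O[Ti](Cl)(C3C=CC=C3)C3C=CC=C3)C1 | intermediate
25 | (3R,3aS,4R,8aR)-3-isopropyl-6,8a-dimethyl-1,2,3,3a,4,5,8,8a-octahydroazulene-3,4-diol (5αH-dauc-8-ene-4β,6β-diol) | CC1=CC[C@@]2(C)CC[C@@](O)(C(C)C)[C@@H]2[C@H](O)C1 | intermediate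
26 | vanillic acid | COc1cc(C(=O)O)ccc1O | starting material
27 | tert-butyldimethylsilyl 4-(tert-butyldimethylsilyloxy)-3-methoxybenzoate | COc1cc(C(=O)O[Si](C)(C)C(C)(C)C)ccc1O[Si](C)(C)C(C)(C)C | intermediate
28 | 4-(tert-butyldimethylsilyloxy)-3-methoxybenzoic acid | COc1cc(C(=O)O)ccc1O[Si](C)(C)C(C)(C)C | intermediate
29 | (1R,4R,5S,6R)-4-hydroxydauc-8-en-6-yl 4-(tert-butyldimethylsilyloxy)-3-methoxybenzoate | COc1cc(C(=O)O[C@@H]2CC(C)=CC[C@@]3(C)CC[C@@](O)(C(C)C)[C@H]23)ccc1O[Si](C)(C)C(C)(C)C | intermediate
30 | (1R,4R,5S,6R,8R,9S)-8,9-epoxy-4-hydroxydaucan-6-yl 4-(tert-butyldimethylsilyloxy)-3-methoxybenzoate | COc1cc(C(=O)O[C@@H]2C[C@@]3(C)O[C@H]3C[C@@]3(C)CC[C@@](O)(C(C)C)[C@H]23)ccc1O[Si](C)(C)C(C)(C)C | intermediate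
31 | (1R,4R,5S,6R,8R,9S)-8,9-epoxy-4-hydroxydaucan-6-yl 4-hydroxy-3-methoxybenzoate | COc1cc(C(=O)O[C@@H]2C[C@@]3(C)O[C@H]3C[C@@]3(C)CC[C@@](O)(C(C)C)[C@H]23)ccc1O | target

Total step count: 18. Longest linear sequence: 17 (steps 1–14 and 16–18). Step 15 is a one-step side branch.

Steps most likely to fail, in order of risk.

First, step 14. Hydrogen-atom transfer to the crowded C5 radical may be slow or may come in part from the β face, so the ring fusion is not set cleanly. Reductive deoxygenation back to the alkene may also compete.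
- The fallback replaces kinetic radical control by thermodynamic enolate control. It sets out from 23 and comes back at 25.
- The titanocene opening is run without regard to C5 and gives dauc-8-ene-4β,6β-diol as C5 epimer mixture F1.
- Dess–Martin periodinane oxidises C6. Brief equilibration with DBU at the now enolisable C5 should gather the material as 4β-hydroxy-5αH-dauc-8-en-6-one F2, in which C6 stands anti to isopropyl and the 4-OH can hydrogen-bond to the ketone.
- LiBH(s-Bu)3 in THF at −78 °C, approaching anti to the angular methyl, should then return 25.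

Second, step 12. On the flat dienone the facial preference may be poor, and enolisation at C3 or C7 or hydride transfer from the isopropyl reagent may compete with addition.
- The fallback adds isopropyl to a saturated, trans-fused ketone in which a β-silyloxy group next to C5 reinforces the shielding of the β face. It sets out from 17, comes back at 25, and bypasses 19, 22 and 23.
- The (5S,6R) diastereomer of 17 is separated and silylated (TESCl, imidazole) to 6β-triethylsilyloxy-5αH-11,12,13-trinordauc-8-en-4-one F3.
- Reagent 21 should add from the α face to give 6β-triethylsilyloxy-5αH-dauc-8-en-4β-ol F4, and TBAF removes the silyl group. The other diastereomers of 17 still feed step 11.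

Third, step 17. The cycloheptene is flexible, so its β face may open up and facial selectivity may be poor or reversed.
- The fallback is the halohydrin route, which places the oxygen on the face opposite to the one the electrophile attacks. It sets out from 29 and comes back at 30.
- NBS in aqueous DME should give, by bromonium formation on the β face and attack of water on the α face at tertiary C8, 9β-bromo-4β,8α-dihydroxy-5αH-daucan-6β-yl 4-(tert-butyldimethylsilyloxy)-3-methoxybenzoate F5.
- DBU then closes F5 by internal SN2 displacement at C9 to the α-epoxide 30.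

Further compounds
F1 | step 14 | dauc-8-ene-4β,6β-diol as C5 epimer mixture | CC1=CC[C@@]2(C)CC[C@@](O)(C(C)C)C2[C@H](O)C1
F2 | step 14 | 4β-hydroxy-5αH-dauc-8-en-6-one | CC1=CC[C@@]2(C)CC[C@@](O)(C(C)C)[C@@H]2C(=O)C1
F3 | step 12 | 6β-triethylsilyloxy-5αH-11,12,13-trinordauc-8-en-4-one | CC1=CC[C@@]2(C)CCC(=O)[C@@H]2[C@H](O[Si](CC)(CC)CC)C1
F4 | step 12 | 6β-triethylsilyloxy-5αH-dauc-8-en-4β-ol | CC1=CC[C@@]2(C)CC[C@@](O)(C(C)C)[C@@H]2[C@H](O[Si](CC)(CC)CC)C1
F5 | step 17 | 9β-bromo-4β,8α-dihydroxy-5αH-daucan-6β-yl 4-(tert-butyldimethylsilyloxy)-3-methoxybenzoate | COc1cc(C(=O)O[C@@H]2C[C@@](C)(O)[C@H](Br)C[C@@]3(C)CC[C@@](O)(C(C)C)[C@H]23)ccc1O[Si](C)(C)C(C)(C)C
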